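The readings come from a simulation from invented constants, noise included.

- If starting material has two ways to go, a catalysed route running with its first power and a loss needing no catalyst running with its square, the yield can be read from a single level: the crossing concentration, the level of starting material at which the two routes consume it equally fast.

| setting | delta | theta | eta |
|---|---|---|---|
| starting material | 0.0500 M | 0.0500 M | 0.0170 M |
| catalyst | 0.00250 M | 0.00130 M | 0.00250 M |
| time |  |  | 9.8 h |

| delta run: time / h | delta run: [product] / M | theta run: time / h | theta run: [product] / M |
|---|---|---|---|
| 0.39 | 3.1 × 10⁻⁴ | 0.39 | 3.3 × 10⁻⁴ |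
| 0.62 | 0.00124 | 0.62 | 5.8 × 10⁻⁴ |
| 0.98 | 0.00249 | 0.98 | 8.6 × 10⁻⁴ |
| 1.6 | 0.00540 | 1.6 | 0.00295 |
| 2.5 | 0.00978 | 2.5 | 0.00568 |
| 3.9 | 0.01560 | 3.9 | 0.00897 |
| 6.2 | 0.02192 | 6.2 | 0.01376 |
| 9.8 | 0.02497 | 9.8 | 0.01750 |

(each reading ± 2 × 10⁻⁴ M)

- how the opening rate goes with [catalyst] round the charge of the delta run: the exponent of the rate at two percent of starting material gone to product
- product in the eta run at 9.8 h, as a share of the starting material charged

- Overall: starting material -> product, with catalyst as catalyst.
- Constant volume, constant temperature.
- What is held in complexes is read along with the free species.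
- An order is taken over about fifteen percent of the charge, up and down.

- We suppose such a loss, as our own reading: in the last stretch the theta run, on less catalyst, climbs by 0.00374 M against 0.00305 M in the delta run, though it stands lower.
- Each bit of starting material then reaches product with the share crossing/(crossing + current level), which sums to: final product = crossing × ln(1 + charge/crossing).
- The eta run has the catalyst charge of the delta run, so we give it the same crossing and assume it has finished by 9.8 h.
- Bound from below: the delta run holds 0.02497 M at 9.8 h and is still climbing. A crossing of 0.0200 M returns about that, 0.0251 M, and it puts the eta run at 72.4%.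
- Bound from above: a crossing of 0.0250 M grants the delta run a further 0.00250 M, although its average climb over the last stretch reads 8.47 × 10⁻⁴ M h⁻¹, less than the 0.00275 M h⁻¹ of the stretch before. That gives the eta run 76.3%.
- The opening order we leave unbracketed: its mark of two percent lies at 0.00100 M, against a scatter of 2 × 10⁻⁴ M.
- The forecast says 0.85 and 65%, with the ground “partial saturation gives more”, which places its yield below our bracket.

    active catalyst + starting material ⇌ catalyst-substrate complex, settled at all times (38.60 M⁻¹)
    catalyst-substrate complex ⇌ product + active catalyst (5.076 h⁻¹, 9.720 M⁻¹ h⁻¹)
    2 starting material → homo dimer (3.272 M⁻¹ h⁻¹)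
    catalyst → active catalyst (0.8640 h⁻¹)

- The flask gives an order of 0.61 and, in the eta run, a yield of 74.7%, which lies between 72.4% and 76.3%. At the mark of two percent of the delta charge, the theta run goes at 0.0020 M h⁻¹ against 0.0031 M h⁻¹ in the delta run, a ratio of 0.66. The loss is the homo dimer. Scaled by catalyst charge, the crossing for the theta run is 0.0104 M, which gives a final product of 0.0183 M, and the theta run reads 0.01750 M at 9.8 h.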